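The earlier runs and the new flask are simulated on assumed constants.

The amber run gains less monomer in chains in its second stretch than in its first: 14.8 % by 1.50 h, then 5.4 percentage points in the equal stretch up to 3.00 h. So I count how many half-lives of the rate a flask lives through.

common to all: free monomer 0.050 M

| charge | transfer agent | initiator | temperature | remark | time |
|---|---|---|---|---|---|
| amber | 10 mM | 5 mM | 90 °C | run made earlier |  |
| noon | 5.00 mM | 5.0 mM | 90 °C |  | 10 h |
| dusk | 5.00 mM | 5.0 mM | 150 °C |  | 10 h |
| winter | 5.00 mM | 5.0 mM | 120 °C |  | 10 h |

- amber (time / h: monomer in chains / %, free monomer / %): 0.250: 3.9, 96.8; 0.417: 6.1, 95.7; 0.833: 9.8, 90.1; 1.50: 14.8, 84.2; 3.00: 20.2, 79.7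

(standard deviation of a reading: 1 percentage point)

- the earlier runs do not show what temperature does; that part of a forecast is a guess
- no earlier run changes the charge of transfer agent; that part of a forecast is a guess

- the best flask by amount of monomer in chains, in percent of the free monomer charged; "all alike" if 1.5 percentage points covers them all (noon / dusk / winter / all alike)
- amount of monomer in chains at the end, in percent of the free monomer charged, noon
- amount of monomer in chains at the end, in percent of the free monomer charged, dusk
- amount of monomer in chains at the end, in percent of the free monomer charged, winter

Taking the fall as exponential, those two gains give 1.03 h for the half-life of the rate, the time in which the making of monomer in chains falls to half; this is a reading and carries the scatter. A run of 10 h holds 9.71 half-lives of that length, so I reckon with a plateau for amber, and a rate that keeps halving totals the first gain divided by one minus the ratio of the gains, which reads 23.3 %, with the scatter of the readings in it. Noon has half of amber's transfer agent and the same initiator. If the agent ends the chains, in step with its charge, noon's half-life is 2.06 h, and the plateau doubles to 46.6 %.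

The weak link is that doubling. Amber's last row adds up to about the whole charge, so free monomer falls as chains grow, and a rate in step with free monomer doubles the logarithm of what is left, not the gain. On that reading amber's plateau leaves 76.7 %; for noon I reckon the square of that, 58.8 %, which gives my estimate of 41.2 % in chains. The runs show no temperature, so I give no count for dusk or winter.

The forecast names noon as best, with 25 % for noon, 7 % for dusk and 13 % for winter, and holds that “Transfer agent normally leaves rate almost unchanged”. My noon stands above it.

    free monomer + initiator → living end + monomer in chains (k = 318 M⁻¹ h⁻¹, Ea = 73.0 kJ mol⁻¹)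
    free monomer + living end → monomer in chains + living end, rate k2*[living end]*[free monomer] (k = 22.0 M⁻¹ h⁻¹, Ea = 72.0 kJ mol⁻¹)
    living end + transfer agent → dead chain (kL = 95.0 M⁻¹ h⁻¹, Ea = 53.0 kJ mol⁻¹)
    2 initiator ⇌ resting dimer, settled at all times (K = 14000 M⁻¹, ΔH = −28.0 kJ mol⁻¹)
    initiator → spent initiator (k = 0.103 h⁻¹, Ea = 108 kJ mol⁻¹)
    monomer in chains → over-reaction product (k = 1.65 × 10⁻⁴ h⁻¹, Ea = 126 kJ mol⁻¹)
    (constants at 90 °C)

Noon gives 39.1 %, dusk 48.8 % and winter 66.2 %, so winter stands highest. Noon's own gains, 30.7 % by 5.00 h and 8.4 points more by 10.0 h, give a half-life of 2.68 h, longer than amber's. Winter's net gains give 1.54 h, so by this count 6.49 half-lives pass there. The neighbour is winter with 4.00 times the initiator: with that half-life and a start rate in step with the charge, winter's 31.6 % of free monomer raised to that power is 1.00 %. The neighbour holds 0 % free monomer and 96.2 % in chains.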